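**Plan**
Retrosynthesis: the two catechols are first masked as acetonides. Both bonds between a bridging CH2 and C1 of a 2,3-dihydroxyphenyl ring are then cut together. Last, the C6–CH2 and C8–CH2 bonds are cut, which leads back to (2S)-pinocembrin.
Enabling feature: each bridging CH2 sits on a ring A carbon next to a free phenol. C8 lies beside 7-OH (its other neighbour is C8a, which carries the ring oxygen O1), and C6 lies between 5-OH and 7-OH. A leaving group on that CH2 can therefore depart as an ortho-quinone methide across C7=O. The far end of each CH2 is the catechol carbon ortho to oxygen, a site that electrophilic substitution avoids but ortho-lithiation and borylation mark exactly.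
Forward: no ring is built. Rings A, B and C arrive intact with pinocembrin, and the two catechol rings come from 2,2-dimethyl-1,3-benzodioxole. The order of joining is C1 units onto ring A (double Mannich reaction), aryl groups onto the C1 units (double boron-to-carbon transfer), then ketal hydrolysis.
Stereochemistry: the only stereocentre, C2 (S), is bought with natural pinocembrin and is only preserved, since no step uses strong base.

Key step: step 3

Assumption: commercial natural pinocembrin is taken to be the (2S)-enantiomer of high enantiomeric purity (to be checked by chiral HPLC), and in step 3 the C8 arm is drawn as reacting before the C6 arm, an order that has no bearing on the product.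

Step 1
Reactants: 1 (2S)-pinocembrin; 2 dimethylmethyleneiminium iodide
Product: 4 (2S)-6,8-bis[(dimethylamino)methyl]-5,7-dihydroxy-2-phenylchroman-4-one, via bis(hydroiodide) salt 3 (not isolated)
Conditions: 2 (2.3 equiv), MeCN, 0 °C to rt; then cold aq NaHCO3, EtOAc
Reagents that add atoms: dimethylmethyleneiminium iodide (compound 2), C=[N+](C)C.[I-]
Why: This is a Mannich-type electrophilic aromatic aminomethylation with a preformed iminium salt, in which C6 and C8 are the only free positions of the phloroglucinol-type ring A, each lies ortho or para to three oxygen substituents and should react far faster than the weakly enolised C3, and the amine stays locked as its hydroiodide until a short cold NaHCO3 wash, so the medium never becomes basic enough to open ring C and C2 stays (S).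

Step 2
Reactants: 5 2,2-dimethyl-1,3-benzodioxole
Product: 8 (2,2-dimethyl-1,3-benzodioxol-4-yl)boronic acid, via 4-lithio-2,2-dimethyl-1,3-benzodioxole 6 (not isolated), via lithium aryltrimethoxyborate 7 (not isolated)
Conditions: n-BuLi, TMEDA, Et2O, 0 °C to rt; B(OMe)3, −78 °C to rt; then 1 M HCl, 0 °C
Reagents that add atoms: trimethyl borate, COB(OC)OC; water, O
Why: This is a directed ortho-metalation followed by electrophilic borylation, in which the dioxole oxygens direct to and acidify the adjacent C4–H (C4 and C7 are equivalent), the quaternary C2 offers no acidic acetal hydrogen, and the aryllithium adds to B(OMe)3 to give a borate that brief cold acid hydrolyses without harming the acid-tolerant catechol acetonide.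

Step 3
Reactants: 4 (2S)-6,8-bis[(dimethylamino)methyl]-5,7-dihydroxy-2-phenylchroman-4-one; 8 (2,2-dimethyl-1,3-benzodioxol-4-yl)boronic acid
Product: 12 (2S)-6,8-bis[(2,2-dimethyl-1,3-benzodioxol-4-yl)methyl]-5,7-dihydroxy-2-phenylchroman-4-one, via 8-methylene ortho-quinone methide 9 (not isolated), via 8-arylmethyl 6-aminomethyl flavanone 10 (not isolated), via 6-methylene ortho-quinone methide 11 (not isolated)
Conditions: 8 (6 equiv), 1,4-dioxane (0.05 M), 90 °C, slow N2 stream; then H2O
Reagents that add atoms: none
Why: Boronic acid 8 condenses with the acidic 7-OH of 4 and is held by the adjacent NMe2 group in a six-membered O–B–N chelate; on heating, the C–N bond of the C8 arm breaks, dimethylamine leaves, and ortho-quinone methide 9 (C7=O, C8=CH2) forms with its carbonyl oxygen still bound to four-coordinate boron, from which the aryl group shifts to the exocyclic CH2 through a six-membered cyclic transition state, re-aromatising ring A to 10, and the same events at the C6 arm through 11 give 12. The closest known reaction types are the 1,4-addition of aryl- and alkenylboron reagents to ortho-quinone methides released in situ from 2-hydroxybenzylamines or 2-hydroxybenzyl ethers, and the aryl transfer of the Petasis borono-Mannich reaction of salicylaldehydes, applied here twice in one substrate. No ring is closed and no stereocentre is created. The selectivity needed is positional on the catechol ring, and it is secured because the transfer is ipso, so carbon bonds exactly where boron stood at C4 of the benzodioxole, while on ring A both sites are meant to react and no free ring A C–H remains that could intercept a quinone methide. C2 only has to survive, which is favoured because the excess of 8 complexes the liberated dimethylamine, the gas stream carries the rest away, and any residual base is taken up by the 7-OH, whose anion lowers the acidity of C3–H and so disfavours E1cB opening of ring C. The ortho-oxygenated, electron-rich aryl group should migrate readily, and the excess of 8 also covers losses by protodeboronation.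

Step 4
Reactants: 12 (2S)-6,8-bis[(2,2-dimethyl-1,3-benzodioxol-4-yl)methyl]-5,7-dihydroxy-2-phenylchroman-4-one
Product: 13 (2S)-6,8-bis(2,3-dihydroxybenzyl)-5,7-dihydroxy-2-phenylchroman-4-one
Conditions: TFA/H2O (9:1), degassed, Ar, 0 °C to rt
Reagents that add atoms: none
Why: This is an acid-catalysed ketal hydrolysis, the standard release of catechols from their acetonides, in which protonation of a dioxole oxygen, opening to the oxocarbenium ion and capture by water liberate acetone, while the base-sensitive C2 centre, the diarylmethane links and the chelated C4 ketone should not be attacked by aqueous acid at room temperature.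

**Compound list**
1 | (2S)-pinocembrin, (2S)-5,7-dihydroxy-2-phenylchroman-4-one | O=C1C[C@@H](c2ccccc2)Oc2cc(O)cc(O)c21 | starting material
2 | dimethylmethyleneiminium iodide | C=[N+](C)C.[I-] | starting material
3 | bis(hydroiodide) of (2S)-6,8-bis[(dimethylamino)methyl]-5,7-dihydroxy-2-phenylchroman-4-one | O=C1C[C@@H](c2ccccc2)Oc2c(C[NH+](C)C)c(O)c(C[NH+](C)C)c(O)c21.[I-].[I-] | intermediate
4 | (2S)-6,8-bis[(dimethylamino)methyl]-5,7-dihydroxy-2-phenylchroman-4-one | O=C1C[C@@H](c2ccccc2)Oc2c(CN(C)C)c(O)c(CN(C)C)c(O)c21 | intermediate
5 | 2,2-dimethyl-1,3-benzodioxole | CC1(C)Oc2ccccc2O1 | starting material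
6 | 4-lithio-2,2-dimethyl-1,3-benzodioxole | [Li]c1cccc2c1OC(C)(C)O2 | intermediate
7 | lithium (2,2-dimethyl-1,3-benzodioxol-4-yl)trimethoxyborate | [Li+].CO[B-](OC)(OC)c1cccc2c1OC(C)(C)O2 | intermediate
8 | (2,2-dimethyl-1,3-benzodioxol-4-yl)boronic acid | CC1(C)Oc2cccc(B(O)O)c2O1 | intermediate
9 | (2S)-6-[(dimethylamino)methyl]-5-hydroxy-8-methylidene-2-phenyl-2,3-dihydrochromene-4,7(8H)-dione, the ortho-quinone methide of the C8 arm, drawn without the boron bound to O7 | O=C1C[C@@H](c2ccccc2)OC2=C1C(O)=C(CN(C)C)C(=O)C2=C | intermediate
10 | (2S)-6-[(dimethylamino)methyl]-8-[(2,2-dimethyl-1,3-benzodioxol-4-yl)methyl]-5,7-dihydroxy-2-phenylchroman-4-one | O=C1C[C@@H](c2ccccc2)Oc2c(Cc3cccc4c3OC(C)(C)O4)c(O)c(CN(C)C)c(O)c21 | intermediate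
11 | (2S)-8-[(2,2-dimethyl-1,3-benzodioxol-4-yl)methyl]-5-hydroxy-6-methylidene-2-phenyl-2,3-dihydrochromene-4,7(6H)-dione, the ortho-quinone methide of the C6 arm, drawn without the boron bound to O7 | O=C1C[C@@H](c2ccccc2)OC2=C(Cc3cccc4c3OC(C)(C)O4)C(=O)C(=C)C(O)=C21 | intermediate
12 | (2S)-6,8-bis[(2,2-dimethyl-1,3-benzodioxol-4-yl)methyl]-5,7-dihydroxy-2-phenylchroman-4-one | O=C1C[C@@H](c2ccccc2)Oc2c(Cc3cccc4c3OC(C)(C)O4)c(O)c(Cc3cccc4c3OC(C)(C)O4)c(O)c21 | intermediate
13 | (2S)-6,8-bis(2,3-dihydroxybenzyl)-5,7-dihydroxy-2-phenylchroman-4-one | O=C1C[C@@H](c2ccccc2)Oc2c(Cc3cccc(O)c3O)c(O)c(Cc3cccc(O)c3O)c(O)c21 | target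

**Step count**
Total step count: 4.
Longest linear sequence: 3 steps (1 → 4 → 12 → 13). The branch 5 → 8 → 12 → 13 is equally long.

**Steps most likely to fail**

Step 3. The aryl shift may be outpaced in three ways: protodeboronation of the boron partner, collapse of the quinone methide onto a boron-bound hydroxyl group to give a cyclic boronate resting state, or oligomerisation. Long heating beside liberated amine may also erode the configuration at C2.
Fallback: the polarity of the methylene is reversed, so that ring A becomes the nucleophile. Commercial 2,3-dihydroxybenzaldehyde is reduced with NaBH4 in MeOH to 2,3-dihydroxybenzyl alcohol F1. Compound 1 is then heated with an excess of F1 and ZnCl2 in 1,4-dioxane. This is a Friedel–Crafts-type ortho-hydroxybenzylation of the kind established for 2-hydroxybenzyl alcohols and 5,7-dihydroxyflavanones, and it should alkylate both C6 and C8. The path sets out from 1, needs none of 4, 8 and 12, and comes back to the route at 13.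

Step 1. The second aminomethylation may stall because the first arm is present as an electron-withdrawing ammonium group. Aminomethylation may also spill over to C3 through the enol. During neutralisation, the zwitterionic product may be lost to the aqueous phase or ring C may open.
Fallback: the C1 units are introduced at the aldehyde oxidation level. Twofold Duff formylation of 1 (hexamethylenetetramine, TFA, then aqueous HCl) should give (2S)-5,7-dihydroxy-4-oxo-2-phenylchroman-6,8-dicarbaldehyde F2. Twofold reductive amination (Me2NH, AcOH, NaBH(OAc)3, 1,2-dichloroethane, rt) leaves the chelated C4 ketone alone and converts both formyl groups into dimethylaminomethyl groups. The path sets out from 1 and comes back to the route at 4.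

Step 4. Strong acid may reversibly open ring C by way of the chalcone and so erode C2. It may also protonate ring A ipso to a benzyl group and shift or shed that group, or cleave the ketals only in part. The freed catechols may be oxidised by air.
Fallback: the catechols are carried as a ketal that falls to hydrogenolysis under neutral conditions.
- Catechol is condensed with dichlorodiphenylmethane (neat, 170 °C) to 2,2-diphenyl-1,3-benzodioxole F3.
- F3 is lithiated and borylated as in step 2 to (2,2-diphenyl-1,3-benzodioxol-4-yl)boronic acid F4.
- Coupling with 4 under the conditions of step 3 should give (2S)-6,8-bis[(2,2-diphenyl-1,3-benzodioxol-4-yl)methyl]-5,7-dihydroxy-2-phenylchroman-4-one F5.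
- H2 (1 atm), Pd/C, THF/MeOH, rt, then releases both catechols.

The path sets out from 4 and comes back to the route at 13.

**Further compounds**
F1 | step 3 | 2,3-dihydroxybenzyl alcohol | OCc1cccc(O)c1O
F2 | step 1 | (2S)-5,7-dihydroxy-4-oxo-2-phenylchroman-6,8-dicarbaldehyde | O=C1C[C@@H](c2ccccc2)Oc2c(C=O)c(O)c(C=O)c(O)c21
F3 | step 4 | 2,2-diphenyl-1,3-benzodioxole | c1ccc(C2(c3ccccc3)Oc3ccccc3O2)cc1
F4 | step 4 | (2,2-diphenyl-1,3-benzodioxol-4-yl)boronic acid | OB(O)c1cccc2c1OC(c1ccccc1)(c1ccccc1)O2
F5 | step 4 | (2S)-6,8-bis[(2,2-diphenyl-1,3-benzodioxol-4-yl)methyl]-5,7-dihydroxy-2-phenylchroman-4-one | O=C1C[C@@H](c2ccccc2)Oc2c(Cc3cccc4c3OC(c3ccccc3)(c3ccccc3)O4)c(O)c(Cc3cccc4c3OC(c3ccccc3)(c3ccccc3)O4)c(O)c21
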